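**Plan**

Numbering: ring A = C1–C5 and C10; ring B = C5–C10; CO2Me and CH3 on C4; CH3 on C8; CH3 and the chain C11–C15 on C9 (C16 = CH3 on C13).
Retrosynthetic cuts, in order: acetate C–O; C14–C15 and C13–CH3 (alkyne carbometalation); ring A C2=C3 unsaturation added as a helper; C4–CH3; ring A across C3–C4 and C1=C10; then C4=C5, C9–C11 and C8–CH3, back to 2-methylcyclohex-2-enone.
Structural feature used: the C1=C10 alkene stands on a former ring B ketone carbon (C10) that is 1,3 to the ester-bearing C4 through C5. C10–C5–C4 can therefore be a 4-oxo-2-enoate (carbonyl plus Michael terminus) that takes up C3–C2–C1 as a propene 1,3-dianion (an allylidene ylide) in one [3+3] Michael–Wittig operation, and the Wittig fixes the alkene at C1=C10.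
Forward order: ring B (conjugate methylation, allylation) → exocyclic enoate → ring A by the [3+3] annulation → C4 methylation → removal of the extra C2=C3 bond → side chain by alkyne carboalumination and acetylation.
Stereochemistry: C8 by catalyst-controlled conjugate addition; C9 by alkylation anti to the C8 methyl; C5 by protonation/equilibration next to the C10 ketone during the annulation; C4 by enolate methylation anti to the C5–C6 bond; C13=C14 (E) by syn-carbometalation.

Key step: step 4

Remark: C4 of 14 and 15 forms as an epimer pair that converges on trienolate 16, so their SMILES leave C4 open; methyl glyoxylate is used as the freshly cracked monomer.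

**Step 1**
Reactants: 1 2-methylcyclohex-2-en-1-one
Product: 3 trimethyl{[(3R)-2,3-dimethylcyclohex-1-en-1-yl]oxy}silane, via aluminium enolate 2 (not isolated)
Conditions: AlMe3, CuTC (copper thiophene-2-carboxylate, monovalent copper, cat.), binaphthol-derived bis(1-phenylethyl)amine phosphoramidite ligand (cat., enantiomer chosen to give 3R), Et2O, −30 °C; then TMSOTf, THF, −30 → 0 °C
Reagents that add atoms: trimethylaluminium C[Al](C)C; trimethylsilyl trifluoromethanesulfonate C[Si](C)(C)OS(=O)(=O)C(F)(F)F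
Why: Copper-catalysed asymmetric conjugate addition of a methylaluminium reagent to the α-substituted enone, in which the chiral copper–phosphoramidite complex selects the enone face and sets C8 (3R); O-silylation of aluminium enolate 2 stores the tetrasubstituted enolate regiochemistry.

**Step 2**
Reactants: 3 trimethyl{[(3R)-2,3-dimethylcyclohex-1-en-1-yl]oxy}silane; 4 allyl bromide
Product: 6 (2S,3R)-2,3-dimethyl-2-(prop-2-en-1-yl)cyclohexan-1-one, via lithium enolate 5 (not isolated)
Conditions: MeLi, THF, 0 → 25 °C; then 4, DMPU, −78 → 0 °C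
Reagents that add atoms: none
Why: Regiospecific lithium enolate generation from the silyl enol ether followed by C-alkylation; allyl bromide should approach anti to the neighbouring C8 methyl on the half-chair enolate, giving the cis-dimethyl ketone with quaternary C9 (2S).

**Step 3**
Reactants: 6 (2S,3R)-2,3-dimethyl-2-(prop-2-en-1-yl)cyclohexan-1-one; 7 methyl glyoxylate
Product: 11 methyl (2E)-2-[(3S,4R)-3,4-dimethyl-2-oxo-3-(prop-2-en-1-yl)cyclohexylidene]acetate, via lithium enolate 8 (not isolated), via lithium aldolate 9 (not isolated), via mesylate 10 (not isolated)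
Conditions: LDA, THF, −78 °C; 7, −78 °C; then MsCl, Et3N, −78 → 25 °C
Reagents that add atoms: none
Why: Directed aldol addition followed by E1cB elimination (aldol condensation): ketone 6 can enolize only toward C5 because C9 is quaternary, and the conjugated (E)-alkylidene with the ester anti to the carbonyl is the expected elimination product; no stereocenter is created.

**Step 4**
Reactants: 11 methyl (2E)-2-[(3S,4R)-3,4-dimethyl-2-oxo-3-(prop-2-en-1-yl)cyclohexylidene]acetate; 12 allyltriphenylphosphonium bromide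
Product: 15 methyl (5S,6R,8aS)-5,6-dimethyl-5-(prop-2-en-1-yl)-1,5,6,7,8,8a-hexahydronaphthalene-1-carboxylate, via allylidenetriphenylphosphorane 13 (not isolated), via Michael adduct ylide 14 (not isolated)
Conditions: 12, n-BuLi, THF, −78 → 0 °C; then 11, −78 → 25 °C; then 60 °C
Reagents that add atoms: none
Why: Ylide 13 adds through its γ-carbon (C3) to C4 of the 4-oxo-2-enoate (Michael addition), the C10 enolate so formed takes a proton back from C3 of the vinylphosphonium to give allylic ylide 14, and the ylide α-carbon (C1) then olefinates the C10 ketone intramolecularly with loss of Ph3PO (Wittig). The closest known reaction type is the Michael–Wittig [3+3] cyclohexadiene annulation of allylidenetriphenylphosphorane with α,β-unsaturated ketones. Ring A closes by 6-exo-trig attack of C1 on the C10 carbonyl (oxaphosphetane, then cycloreversion), so the new alkene can only be C1=C10. C5 is the new stereocenter that matters: it is α to the C10 ketone in 14 and should settle, by axial protonation and by equilibration, with the C4 branch equatorial on the ring B chair and anti to the axial C9 methyl (H5 cis to that methyl, as in the target), after which the Wittig closure locks it; C4 forms as an epimer pair that is erased in step 5. The step needs 1,4- over 1,2-addition, attack at C4 and not C5, and γ- over α-attack of the ylide: the C10 carbonyl is shielded by the quaternary C9 and the substituted C5, C4 is the unhindered terminus β to the ketone, and only the γ-adduct can go on to a six-membered ring.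

**Step 5**
Reactants: 15 methyl (5S,6R,8aS)-5,6-dimethyl-5-(prop-2-en-1-yl)-1,5,6,7,8,8a-hexahydronaphthalene-1-carboxylate
Product: 17 methyl (1S,5S,6R,8aR)-1,5,6-trimethyl-5-(prop-2-en-1-yl)-1,5,6,7,8,8a-hexahydronaphthalene-1-carboxylate, via lithium trienolate 16 (not isolated)
Conditions: LDA, THF, −78 °C; MeI, −78 → −30 °C
Reagents that add atoms: iodomethane CI
Why: α-Alkylation of an extended ester enolate: ring A of trienolate 16 is nearly flat with C6 of ring B on one face next to C4, so iodomethane should enter on the H5 face, anti to the C5–C6 bond, setting C4 (1S) with the methyl cis to H5 and the ester cis to C6.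

**Step 6**
Reactants: 17 methyl (1S,5S,6R,8aR)-1,5,6-trimethyl-5-(prop-2-en-1-yl)-1,5,6,7,8,8a-hexahydronaphthalene-1-carboxylate
Product: 19 methyl (1S,5S,6R,8aR)-5-(3-hydroxypropyl)-1,5,6-trimethyl-1,5,6,7,8,8a-hexahydronaphthalene-1-carboxylate, via alkylborane 18 (not isolated)
Conditions: 9-BBN, THF, 0 → 25 °C; then NaBO3·4H2O, H2O, 25 °C
Reagents that add atoms: sodium perborate [Na+].[O-]OB=O
Why: Hydroboration–oxidation: 9-BBN adds anti-Markovnikov to the monosubstituted alkene far faster than to the hindered ring diene, and perborate oxidizes the C–B bond under mild conditions that spare the ester; no stereocenter is created.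

**Step 7**
Reactants: 19 methyl (1S,5S,6R,8aR)-5-(3-hydroxypropyl)-1,5,6-trimethyl-1,5,6,7,8,8a-hexahydronaphthalene-1-carboxylate
Product: 20 methyl (1S,5S,6R,8aR)-5-(3-hydroxypropyl)-1,5,6-trimethyl-1,2,3,5,6,7,8,8a-octahydronaphthalene-1-carboxylate
Conditions: 2-nitrobenzenesulfonylhydrazide, Et3N, CH2Cl2, 25 °C
Reagents that add atoms: none
Why: Diimide reduction (concerted syn transfer of H2 from HN=NH generated in the flask): the cis-disubstituted, conjugated C2=C3 bond should react much faster than the trisubstituted C1=C10 bond flanked by the quaternary C9; no stereocenter is created.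

**Step 8**
Reactants: 20 methyl (1S,5S,6R,8aR)-5-(3-hydroxypropyl)-1,5,6-trimethyl-1,2,3,5,6,7,8,8a-octahydronaphthalene-1-carboxylate
Product: 21 methyl (1S,5S,6R,8aR)-1,5,6-trimethyl-5-(3-oxopropyl)-1,2,3,5,6,7,8,8a-octahydronaphthalene-1-carboxylate
Conditions: Dess–Martin periodinane, NaHCO3, CH2Cl2, 0 → 25 °C
Reagents that add atoms: none
Why: Dess–Martin oxidation of the primary alcohol to the aldehyde under buffered conditions; the alkene and the ester are inert.

**Step 9**
Reactants: 21 methyl (1S,5S,6R,8aR)-1,5,6-trimethyl-5-(3-oxopropyl)-1,2,3,5,6,7,8,8a-octahydronaphthalene-1-carboxylate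
Product: 22 methyl (1S,5S,6R,8aR)-5-(but-3-yn-1-yl)-1,5,6-trimethyl-1,2,3,5,6,7,8,8a-octahydronaphthalene-1-carboxylate
Conditions: dimethyl (1-diazo-2-oxopropyl)phosphonate, K2CO3, MeOH, 0 → 25 °C
Reagents that add atoms: dimethyl (1-diazo-2-oxopropyl)phosphonate CC(=O)C(=[N+]=[N-])P(=O)(OC)OC
Why: Ohira–Bestmann (Seyferth–Gilbert) homologation: the diazomethylphosphonate anion made in the flask adds to the aldehyde and the resulting alkylidene carbene rearranges to the terminal alkyne; the C4 ester has no α-hydrogen and should survive K2CO3/MeOH.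

**Step 10**
Reactants: 22 methyl (1S,5S,6R,8aR)-5-(but-3-yn-1-yl)-1,5,6-trimethyl-1,2,3,5,6,7,8,8a-octahydronaphthalene-1-carboxylate
Product: 24 methyl (1S,5S,6R,8aR)-5-[(3E)-5-hydroxy-3-methylpent-3-en-1-yl]-1,5,6-trimethyl-1,2,3,5,6,7,8,8a-octahydronaphthalene-1-carboxylate, via alkenylalane 23 (not isolated)
Conditions: AlMe3, Cp2ZrCl2 (cat.), H2O (1.5 equiv), CH2Cl2, −20 °C; then (CH2O)n, THF, 0 → 25 °C
Reagents that add atoms: trimethylaluminium C[Al](C)C; paraformaldehyde (as formaldehyde) C=O
Why: Zirconium-catalysed carboalumination (Negishi) adds CH3 and Al syn across the alkyne with the methyl on the internal carbon, and the C–Al bond, cis to that methyl, is hydroxymethylated with retention to give the (E)-allylic alcohol; the low temperature of the water-accelerated variant should spare the hindered ester.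

**Step 11**
Reactants: 24 methyl (1S,5S,6R,8aR)-5-[(3E)-5-hydroxy-3-methylpent-3-en-1-yl]-1,5,6-trimethyl-1,2,3,5,6,7,8,8a-octahydronaphthalene-1-carboxylate
Product: 25 methyl (1S,5S,6R,8aR)-5-[(3E)-5-(acetyloxy)-3-methylpent-3-en-1-yl]-1,5,6-trimethyl-1,2,3,5,6,7,8,8a-octahydronaphthalene-1-carboxylate
Conditions: Ac2O, pyridine, DMAP (cat.), CH2Cl2, 0 → 25 °C
Reagents that add atoms: acetic anhydride CC(=O)OC(C)=O
Why: DMAP-catalysed O-acylation of the primary allylic alcohol; no stereocenter is touched.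

**Compound list**

1 | 2-methylcyclohex-2-en-1-one | CC1=CCCCC1=O | starting material
2 | dimethylaluminium (3R)-2,3-dimethylcyclohex-1-en-1-olate | C[Al](C)OC1=C(C)[C@H](C)CCC1 | intermediate
3 | trimethyl{[(3R)-2,3-dimethylcyclohex-1-en-1-yl]oxy}silane | C[Si](C)(C)OC1=C(C)[C@H](C)CCC1 | intermediate
4 | allyl bromide (3-bromoprop-1-ene) | C=CCBr | starting material
5 | lithium (3R)-2,3-dimethylcyclohex-1-en-1-olate | [Li]OC1=C(C)[C@H](C)CCC1 | intermediate
6 | (2S,3R)-2,3-dimethyl-2-(prop-2-en-1-yl)cyclohexan-1-one | O=C1CCC[C@@H](C)[C@]1(C)CC=C | intermediate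
7 | methyl glyoxylate (methyl 2-oxoacetate) | COC(=O)C=O | starting material
8 | lithium (5R,6S)-5,6-dimethyl-6-(prop-2-en-1-yl)cyclohex-1-en-1-olate | [Li]OC1=CCC[C@@H](C)[C@]1(C)CC=C | intermediate
9 | methyl 2-[(3S,4R)-3,4-dimethyl-2-oxo-3-(prop-2-en-1-yl)cyclohexyl]-2-(lithiooxy)acetate (diastereomer mixture at the two new centres) | COC(=O)C(O[Li])C1CC[C@@H](C)[C@](C)(CC=C)C1=O | intermediate
10 | methyl 2-[(3S,4R)-3,4-dimethyl-2-oxo-3-(prop-2-en-1-yl)cyclohexyl]-2-[(methanesulfonyl)oxy]acetate (diastereomer mixture) | COC(=O)C(OS(C)(=O)=O)C1CC[C@@H](C)[C@](C)(CC=C)C1=O | intermediate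
11 | methyl (2E)-2-[(3S,4R)-3,4-dimethyl-2-oxo-3-(prop-2-en-1-yl)cyclohexylidene]acetate | COC(=O)/C=C1\CC[C@@H](C)[C@](C)(CC=C)C1=O | intermediate
12 | allyltriphenylphosphonium bromide | C=CC[P+](c1ccccc1)(c1ccccc1)c1ccccc1.[Br-] | starting material
13 | allylidenetriphenylphosphorane | C=CC=P(c1ccccc1)(c1ccccc1)c1ccccc1 | intermediate
14 | methyl 2-[(1S,3S,4R)-3,4-dimethyl-2-oxo-3-(prop-2-en-1-yl)cyclohexyl]-5-(triphenyl-λ5-phosphanylidene)pent-3-enoate (C2 epimers) | COC(=O)C(C=CC=P(c1ccccc1)(c1ccccc1)c1ccccc1)[C@@H]1CC[C@@H](C)[C@](C)(CC=C)C1=O | intermediate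
15 | methyl (5S,6R,8aS)-5,6-dimethyl-5-(prop-2-en-1-yl)-1,5,6,7,8,8a-hexahydronaphthalene-1-carboxylate (C1 epimers) | COC(=O)C1C=CC=C2[C@H]1CC[C@@H](C)[C@]2(C)CC=C | intermediate
16 | lithium trienolate of 15 (C4=C(OMe)OLi) | [Li]OC(OC)=C1C=CC=C2[C@H]1CC[C@@H](C)[C@]2(C)CC=C | intermediate
17 | methyl (1S,5S,6R,8aR)-1,5,6-trimethyl-5-(prop-2-en-1-yl)-1,5,6,7,8,8a-hexahydronaphthalene-1-carboxylate | COC(=O)[C@@]1(C)C=CC=C2[C@H]1CC[C@@H](C)[C@]2(C)CC=C | intermediate
18 | B-alkyl-9-borabicyclo[3.3.1]nonane adduct of 17 (boron on the chain terminus) | COC(=O)[C@@]1(C)C=CC=C2[C@H]1CC[C@@H](C)[C@]2(C)CCCB1C2CCCC1CCC2 | intermediate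
19 | methyl (1S,5S,6R,8aR)-5-(3-hydroxypropyl)-1,5,6-trimethyl-1,5,6,7,8,8a-hexahydronaphthalene-1-carboxylate | COC(=O)[C@@]1(C)C=CC=C2[C@H]1CC[C@@H](C)[C@]2(C)CCCO | intermediate
20 | methyl (1S,5S,6R,8aR)-5-(3-hydroxypropyl)-1,5,6-trimethyl-1,2,3,5,6,7,8,8a-octahydronaphthalene-1-carboxylate | COC(=O)[C@@]1(C)CCC=C2[C@H]1CC[C@@H](C)[C@]2(C)CCCO | intermediate
21 | methyl (1S,5S,6R,8aR)-1,5,6-trimethyl-5-(3-oxopropyl)-1,2,3,5,6,7,8,8a-octahydronaphthalene-1-carboxylate | COC(=O)[C@@]1(C)CCC=C2[C@H]1CC[C@@H](C)[C@]2(C)CCC=O | intermediate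
22 | methyl (1S,5S,6R,8aR)-5-(but-3-yn-1-yl)-1,5,6-trimethyl-1,2,3,5,6,7,8,8a-octahydronaphthalene-1-carboxylate | COC(=O)[C@@]1(C)CCC=C2[C@H]1CC[C@@H](C)[C@]2(C)CCC#C | intermediate
23 | methyl (1S,5S,6R,8aR)-5-[(3E)-4-(dimethylalumanyl)-3-methylbut-3-en-1-yl]-1,5,6-trimethyl-1,2,3,5,6,7,8,8a-octahydronaphthalene-1-carboxylate | COC(=O)[C@@]1(C)CCC=C2[C@H]1CC[C@@H](C)[C@]2(C)CC/C(C)=C/[Al](C)C | intermediate
24 | methyl (1S,5S,6R,8aR)-5-[(3E)-5-hydroxy-3-methylpent-3-en-1-yl]-1,5,6-trimethyl-1,2,3,5,6,7,8,8a-octahydronaphthalene-1-carboxylate | COC(=O)[C@@]1(C)CCC=C2[C@H]1CC[C@@H](C)[C@]2(C)CC/C(C)=C/CO | intermediate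
25 | methyl (1S,5S,6R,8aR)-5-[(3E)-5-(acetyloxy)-3-methylpent-3-en-1-yl]-1,5,6-trimethyl-1,2,3,5,6,7,8,8a-octahydronaphthalene-1-carboxylate | COC(=O)[C@@]1(C)CCC=C2[C@H]1CC[C@@H](C)[C@]2(C)CC/C(C)=C/COC(C)=O | target

Total step count: 11. Longest linear sequence: 11 steps (1 → 25).

**Steps most likely to fail**

Step 4. The ylide may attack through its α-carbon or add 1,2, the basic ylide may enolize 11 at C6, or the Wittig closure may stall at the hindered C10 ketone. The fallback builds the same ring at the saturated oxidation level by a reductive carbonyl–carbonyl coupling and sets out from 11. Copper-catalysed conjugate addition of [2-(1,3-dioxolan-2-yl)ethyl]magnesium bromide at C4 (CuBr·SMe2, TMSCl, THF, −78 °C) gives keto ester acetal F1. Aqueous HCl in THF frees keto aldehyde F2. Intramolecular McMurry coupling of the C1 aldehyde with the C10 ketone (TiCl3(DME)1.5, Zn–Cu couple, DME, reflux; low-valent titanium) gives monoene ester F3, with C2–C3 already saturated. Methylation (LDA, THF, −78 °C; MeI) gives allyl ester F4, and 9-BBN followed by NaBO3 returns to the route at 20, so that step 7 is not needed.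

Step 5. Alkylation of the extended enolate may stray to C2 or C10, or the flat ring may give poor facial selectivity at C4. The fallback methylates a simple ester enolate on the half-chair monoene instead and sets out from 15. 9-BBN then NaBO3 gives diene alcohol F5, and diimide reduction (2-nitrobenzenesulfonylhydrazide, Et3N) gives monoene alcohol F6. The dianion of F6 (LDA, 2.2 equiv, THF, −78 °C), which has only the α-position available, is then methylated with MeI equatorially, anti to the C5–C6 bond, and returns to the route at 20.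

Step 10. The C4 ester may be attacked by AlMe3, or capture of the alkenylalane by formaldehyde may be incomplete. The fallback builds the trisubstituted alkene by carbonyl olefination and sets out from aldehyde 21. MeMgBr (THF, −78 °C) gives secondary alcohol F7, and Dess–Martin oxidation gives methyl ketone F8. Horner–Wadsworth–Emmons reaction (triethyl phosphonoacetate, NaH, THF) gives (E)-enoate F9, with the minor Z isomer removed by chromatography. DIBAL-H (diisobutylaluminium hydride, CH2Cl2, −78 °C) should reduce the unhindered conjugated ethyl ester faster than the neopentyl C4 methyl ester and returns to the route at 24.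

**Further compounds**

F1 | step 4 | methyl 4-(1,3-dioxolan-2-yl)-2-[(1S,3S,4R)-3,4-dimethyl-2-oxo-3-(prop-2-en-1-yl)cyclohexyl]butanoate (C2 epimers) | COC(=O)C(CCC1OCCO1)[C@@H]1CC[C@@H](C)[C@](C)(CC=C)C1=O
F2 | step 4 | methyl 2-[(1S,3S,4R)-3,4-dimethyl-2-oxo-3-(prop-2-en-1-yl)cyclohexyl]-5-oxopentanoate (C2 epimers) | COC(=O)C(CCC=O)[C@@H]1CC[C@@H](C)[C@](C)(CC=C)C1=O
F3 | step 4 | methyl (5S,6R,8aS)-5,6-dimethyl-5-(prop-2-en-1-yl)-1,2,3,5,6,7,8,8a-octahydronaphthalene-1-carboxylate (C1 epimers) | COC(=O)C1CCC=C2[C@H]1CC[C@@H](C)[C@]2(C)CC=C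
F4 | step 4 | methyl (1S,5S,6R,8aR)-1,5,6-trimethyl-5-(prop-2-en-1-yl)-1,2,3,5,6,7,8,8a-octahydronaphthalene-1-carboxylate | COC(=O)[C@@]1(C)CCC=C2[C@H]1CC[C@@H](C)[C@]2(C)CC=C
F5 | step 5 | methyl (5S,6R,8aS)-5-(3-hydroxypropyl)-5,6-dimethyl-1,5,6,7,8,8a-hexahydronaphthalene-1-carboxylate (C1 epimers) | COC(=O)C1C=CC=C2[C@H]1CC[C@@H](C)[C@]2(C)CCCO
F6 | step 5 | methyl (5S,6R,8aS)-5-(3-hydroxypropyl)-5,6-dimethyl-1,2,3,5,6,7,8,8a-octahydronaphthalene-1-carboxylate (C1 epimers) | COC(=O)C1CCC=C2[C@H]1CC[C@@H](C)[C@]2(C)CCCO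
F7 | step 10 | methyl (1S,5S,6R,8aR)-5-(3-hydroxybutyl)-1,5,6-trimethyl-1,2,3,5,6,7,8,8a-octahydronaphthalene-1-carboxylate (carbinol epimers) | COC(=O)[C@@]1(C)CCC=C2[C@H]1CC[C@@H](C)[C@]2(C)CCC(C)O
F8 | step 10 | methyl (1S,5S,6R,8aR)-1,5,6-trimethyl-5-(3-oxobutyl)-1,2,3,5,6,7,8,8a-octahydronaphthalene-1-carboxylate | COC(=O)[C@@]1(C)CCC=C2[C@H]1CC[C@@H](C)[C@]2(C)CCC(C)=O
F9 | step 10 | methyl (1S,5S,6R,8aR)-5-[(3E)-5-ethoxy-3-methyl-5-oxopent-3-en-1-yl]-1,5,6-trimethyl-1,2,3,5,6,7,8,8a-octahydronaphthalene-1-carboxylate | COC(=O)[C@@]1(C)CCC=C2[C@H]1CC[C@@H](C)[C@]2(C)CC/C(C)=C/C(=O)OCC
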